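**Plan**
- Retrosynthetic cuts: the C2 CH2OH goes back to a C2 formyl group; the C1–C2 bond of ring B to an aldehyde enamine plus a ring C para-quinone methide; the C1–C8a bond to a ring A arylmagnesium plus a ring C aldehyde; C3=C4 to a Horner–Wadsworth–Emmons olefination; the formyl group to a terminal alkene.
- Enabling feature: the free 4-OH of ring C is para to C1, so C1 can become the exocyclic carbon of a para-quinone methide, and C2 is the α-carbon of the side-chain carbon once that carbon is an aldehyde.
- Forward order: one silyl ether of syringaldehyde supplies ring C and, after iodination, ring A; olefination builds C3=C4 with an allyl arm; iodine–magnesium exchange joins ring C at C1 as a benzhydryl acetate; alkene cleavage gives the aldehyde; ring B closes last.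
- Stereochemistry: both centres arise in the ring closure. The (R)-pyrrolidine catalyst fixes C2 as R, the cyclic transition state puts the C1 aryl group trans (1S), and the final reduction touches neither.

Key step: step 7

Remark: positions follow dihydronaphthalene numbering (C1 bears ring C, C2 the CH2OH, C3 the CO2Me, C4 the vinylic CH, C4a/C8a the ring A fusion carbons). The target SMILES encodes the trans (1S,2R) isomer. Both phenols are carried as TBS ethers, so one fluoride treatment frees them in the ring-closing step and no separate deprotection follows. The benzhydryl carbon is carried racemic because it becomes planar in the quinone methide.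

**Step 1**
Reactants: 1 syringaldehyde
Product: 2 4-(tert-butyldimethylsilyloxy)-3,5-dimethoxybenzaldehyde
Conditions: TBSCl, imidazole, DMF, rt
Reagents that add atoms: tert-butyldimethylsilyl chloride, CC(C)(C)[Si](C)(C)Cl
Why: Imidazole-promoted silyl ether formation on the acidic syringyl phenol is routine and leaves the aldehyde untouched.

**Step 2**
Reactants: 2 4-(tert-butyldimethylsilyloxy)-3,5-dimethoxybenzaldehyde
Product: 3 4-(tert-butyldimethylsilyloxy)-2-iodo-3,5-dimethoxybenzaldehyde
Conditions: I2, CF3CO2Ag, CH2Cl2, 0 °C → rt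
Reagents that add atoms: iodine, II
Why: Electrophilic aromatic iodination can only occur at the two equivalent free positions, each ortho and para to a methoxy group; the first iodine slows a second substitution and the aryl silyl ether should tolerate the CF3CO2H released.

**Step 3**
Reactants: 4 trimethyl phosphonoacetate; 5 allyl bromide
Product: 6 methyl 2-(dimethoxyphosphoryl)pent-4-enoate (racemic)
Conditions: NaH, THF, 0 °C → rt (4 in slight excess)
Reagents that add atoms: none
Why: SN2 C-alkylation of the sodium phosphonoacetate carbanion with an allylic bromide is standard, and a slight excess of 4 suppresses double allylation.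

**Step 4**
Reactants: 3 4-(tert-butyldimethylsilyloxy)-2-iodo-3,5-dimethoxybenzaldehyde; 6 methyl 2-(dimethoxyphosphoryl)pent-4-enoate
Product: 7 methyl (2E)-2-{[4-(tert-butyldimethylsilyloxy)-2-iodo-3,5-dimethoxyphenyl]methylidene}pent-4-enoate
Conditions: NaH, THF, 0 °C → rt (carbanion of 6 preformed, then 3)
Reagents that add atoms: none
Why: Horner–Wadsworth–Emmons olefination of an aryl aldehyde with an α-branched phosphonoacetate should give mainly the E alkene (aryl trans to CO2Me, cis to the allyl CH2), which is the geometry ring closure needs; the minor Z isomer is removed by chromatography and the non-nucleophilic carbanion spares the aryl silyl ether.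

**Step 5**
Reactants: 7 methyl (2E)-2-{[4-(tert-butyldimethylsilyloxy)-2-iodo-3,5-dimethoxyphenyl]methylidene}pent-4-enoate; 2 4-(tert-butyldimethylsilyloxy)-3,5-dimethoxybenzaldehyde
Product: 10 racemic methyl (2E)-2-[(2-{acetoxy[4-(tert-butyldimethylsilyloxy)-3,5-dimethoxyphenyl]methyl}-4-(tert-butyldimethylsilyloxy)-3,5-dimethoxyphenyl)methylidene]pent-4-enoate, via arylmagnesium chloride 8 (not isolated), via chloromagnesium alkoxide 9 (not isolated)
Conditions: iPrMgCl·LiCl, THF, −30 °C; then 2, −30 → −10 °C; then Ac2O, −10 → 0 °C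
Reagents that add atoms: acetic anhydride, CC(=O)OC(C)=O
Why: Iodine–magnesium exchange on an aryl iodide is faster at low temperature than attack on the hindered conjugated methyl ester, the arylmagnesium adds 1,2 to the aldehyde (Grignard addition), and acetylation of the alkoxide in the same flask both prevents oxa-Michael closure onto the acrylate and installs the leaving group; the new benzhydryl centre forms racemic and is erased in step 7.

**Step 6**
Reactants: 10 racemic benzhydryl acetate with the allyl arm
Product: 12 racemic methyl (2E)-2-[(2-{acetoxy[4-(tert-butyldimethylsilyloxy)-3,5-dimethoxyphenyl]methyl}-4-(tert-butyldimethylsilyloxy)-3,5-dimethoxyphenyl)methylidene]-4-oxobutanoate, via vicinal diol 11 (not isolated)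
Conditions: OsO4 (2 mol %), NaIO4, 2,6-lutidine, dioxane/H2O 3:1, rt; used promptly
Reagents that add atoms: osmium tetroxide, O=[Os](=O)(=O)=O (its oxo groups, restored by sodium periodate, [Na+].[O-]I(=O)(=O)=O, and water, O, supply the carbonyl oxygen)
Why: In the Lemieux–Johnson oxidation the monosubstituted terminal alkene is osmylated much faster than the hindered, ester-conjugated trisubstituted C3=C4 bond, and the lutidine buffer should keep the benzhydryl acetate and the β,γ-unsaturated aldehyde intact.

**Step 7**
Reactants: 12 racemic bis-silyl benzhydryl acetate aldehyde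
Product: 16 methyl (1S,2R)-2-formyl-7-hydroxy-1-(4-hydroxy-3,5-dimethoxyphenyl)-6,8-dimethoxy-1,2-dihydronaphthalene-3-carboxylate, via bisphenol acetate 13 (not isolated), via quinone methide 14 (not isolated), via dienamine 15 (not isolated)
Conditions: (R)-2-[methoxy(diphenyl)methyl]pyrrolidine (20 mol %), AcOH (4 equiv), then Bu4NF (2.2 equiv) added last, THF/CH2Cl2, −40 → −10 °C; crude product taken on at once
Reagents that add atoms: none
Why: Fluoride removes both aryl silyl groups to give 13, whose ring C phenol(ate) expels acetate by 1,6-elimination to the quinone methide 14, while the pyrrolidine condenses with the aldehyde to the E-dienamine 15; the enamine α-carbon C2 then adds to the methide carbon C1, ring C returns to a phenol, and hydrolysis of the iminium ion releases 16 and the catalyst. The closest known reaction types are the aminocatalytic α-alkylation of aldehydes by 1,6-addition of their enamines to para-quinone methides and the fluoride-triggered release of quinone methides from silylated para-hydroxybenzyl esters; a methyl ether catalyst is chosen because a silyl ether catalyst would not survive the fluoride. Ring B closes in a 6-(enolexo)-exo-trig mode through C1, C2, C3, C4, C4a and C8a. C2 is set by the catalyst, whose methoxydiphenylmethyl arm blocks one face of the enamine so that C1 bonds to the other (2R with the R-pyrrolidine), and C1 is set by the half-chair transition state, which holds the syringyl group pseudoaxial, away from the C8 methoxy group and anti to the iminium carbon (1S, trans); the trans aldehyde is also the more stable C2 epimer. The step needs α- rather than γ-attack of the dienamine and amine-catalysed rather than base-mediated closure: C4 and C1 sit on adjacent ring A carbons, so only C2 can reach C1 in a six-membered ring, and the acetic acid buffer keeps free dienolate low while the tethered enamine captures 14 as it forms.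

**Step 8**
Reactants: 16 methyl (1S,2R)-2-formyl-7-hydroxy-1-(4-hydroxy-3,5-dimethoxyphenyl)-6,8-dimethoxy-1,2-dihydronaphthalene-3-carboxylate
Product: 17 methyl (1S,2R)-7-hydroxy-1-(4-hydroxy-3,5-dimethoxyphenyl)-2-(hydroxymethyl)-6,8-dimethoxy-1,2-dihydronaphthalene-3-carboxylate
Conditions: NaBH4, MeOH/THF, −40 °C; AcOH, pH 7 buffer
Reagents that add atoms: none
Why: Borohydride reduction takes the aldehyde and not the conjugated methyl ester, and a cold, short reaction with a buffered quench should avoid C2 epimerization, C3=C4 migration and lactonization of the new γ-hydroxy ester, so neither stereocentre is touched.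

**Compound list**
1 | syringaldehyde (4-hydroxy-3,5-dimethoxybenzaldehyde) | COc1cc(C=O)cc(OC)c1O | starting material
2 | 4-(tert-butyldimethylsilyloxy)-3,5-dimethoxybenzaldehyde | COc1cc(C=O)cc(OC)c1O[Si](C)(C)C(C)(C)C | intermediate
3 | 4-(tert-butyldimethylsilyloxy)-2-iodo-3,5-dimethoxybenzaldehyde | COc1cc(C=O)c(I)c(OC)c1O[Si](C)(C)C(C)(C)C | intermediate
4 | trimethyl phosphonoacetate | COC(=O)CP(=O)(OC)OC | starting material
5 | allyl bromide | C=CCBr | starting material
6 | methyl 2-(dimethoxyphosphoryl)pent-4-enoate (racemic) | COC(=O)C(CC=C)P(=O)(OC)OC | intermediate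
7 | methyl (2E)-2-{[4-(tert-butyldimethylsilyloxy)-2-iodo-3,5-dimethoxyphenyl]methylidene}pent-4-enoate | COC(=O)/C(CC=C)=C/c1cc(OC)c(O[Si](C)(C)C(C)(C)C)c(OC)c1I | intermediate
8 | arylmagnesium chloride from 7 (formed in the flask) | COC(=O)/C(CC=C)=C/c1cc(OC)c(O[Si](C)(C)C(C)(C)C)c(OC)c1[Mg]Cl | intermediate
9 | chloromagnesium benzhydryl alkoxide (racemic, formed in the flask) | COC(=O)/C(CC=C)=C/c1cc(OC)c(O[Si](C)(C)C(C)(C)C)c(OC)c1C(O[Mg]Cl)c1cc(OC)c(O[Si](C)(C)C(C)(C)C)c(OC)c1 | intermediate
10 | methyl (2E)-2-[(2-{acetoxy[4-(tert-butyldimethylsilyloxy)-3,5-dimethoxyphenyl]methyl}-4-(tert-butyldimethylsilyloxy)-3,5-dimethoxyphenyl)methylidene]pent-4-enoate (racemic) | COC(=O)/C(CC=C)=C/c1cc(OC)c(O[Si](C)(C)C(C)(C)C)c(OC)c1C(OC(C)=O)c1cc(OC)c(O[Si](C)(C)C(C)(C)C)c(OC)c1 | intermediate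
11 | 4,5-dihydroxypentanoate diol from 10 (diastereomer mixture, formed in the flask) | COC(=O)/C(CC(O)CO)=C/c1cc(OC)c(O[Si](C)(C)C(C)(C)C)c(OC)c1C(OC(C)=O)c1cc(OC)c(O[Si](C)(C)C(C)(C)C)c(OC)c1 | intermediate
12 | methyl (2E)-2-[(2-{acetoxy[4-(tert-butyldimethylsilyloxy)-3,5-dimethoxyphenyl]methyl}-4-(tert-butyldimethylsilyloxy)-3,5-dimethoxyphenyl)methylidene]-4-oxobutanoate (racemic) | COC(=O)/C(CC=O)=C/c1cc(OC)c(O[Si](C)(C)C(C)(C)C)c(OC)c1C(OC(C)=O)c1cc(OC)c(O[Si](C)(C)C(C)(C)C)c(OC)c1 | intermediate
13 | methyl (2E)-2-[(2-{acetoxy(4-hydroxy-3,5-dimethoxyphenyl)methyl}-4-hydroxy-3,5-dimethoxyphenyl)methylidene]-4-oxobutanoate (racemic, formed in the flask) | COC(=O)/C(CC=O)=C/c1cc(OC)c(O)c(OC)c1C(OC(C)=O)c1cc(OC)c(O)c(OC)c1 | intermediate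
14 | ring C para-quinone methide: methyl (2E)-2-[(2-{(3,5-dimethoxy-4-oxocyclohexa-2,5-dien-1-ylidene)methyl}-4-hydroxy-3,5-dimethoxyphenyl)methylidene]-4-oxobutanoate (formed in the flask) | COC(=O)/C(CC=O)=C/c1cc(OC)c(O)c(OC)c1C=C1C=C(OC)C(=O)C(OC)=C1 | intermediate
15 | E-dienamine of 14 with (R)-2-[methoxy(diphenyl)methyl]pyrrolidine (formed in the flask) | COC(=O)/C(=C/c1cc(OC)c(O)c(OC)c1C=C1C=C(OC)C(=O)C(OC)=C1)/C=C/N1CCC[C@@H]1C(OC)(c1ccccc1)c1ccccc1 | intermediate
16 | methyl (1S,2R)-2-formyl-7-hydroxy-1-(4-hydroxy-3,5-dimethoxyphenyl)-6,8-dimethoxy-1,2-dihydronaphthalene-3-carboxylate | COC(=O)C1=Cc2cc(OC)c(O)c(OC)c2[C@H](c2cc(OC)c(O)c(OC)c2)[C@H]1C=O | intermediate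
17 | methyl (1S,2R)-7-hydroxy-1-(4-hydroxy-3,5-dimethoxyphenyl)-2-(hydroxymethyl)-6,8-dimethoxy-1,2-dihydronaphthalene-3-carboxylate | COC(=O)C1=Cc2cc(OC)c(O)c(OC)c2[C@H](c2cc(OC)c(O)c(OC)c2)[C@H]1CO | target

**Step count**
Total: 8 steps. Longest linear sequence: 7 steps (1, 2, 4, 5, 6, 7, 8) from syringaldehyde; step 3 is a one-step side branch.

**Steps most likely to fail**

Step 7. The acetate and fluoride salts may enolize the doubly activated C2 methylene, so that part of the ring closure runs through a free dienolate without the catalyst and enantiopurity erodes. The aldehyde may also drift into conjugation before the methide appears. The fallback separates phenol release from C–C bond formation through a storable sulfone, the established base-releasable quinone methide precursor. Setting out from 12, desilylation with Bu4NF/AcOH in the presence of excess TolSO2Na (THF/DMF, −20 °C) should let sulfinate intercept the methide and give the racemic bisphenol benzhydryl p-tolyl sulfone F1, which is isolated. F1 with the same pyrrolidine catalyst in toluene over aqueous NaHCO3 at 0 °C should release 14 slowly at the phase boundary, with no soluble base in the organic phase, and the dienamine closes it to 16, where the route is rejoined.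

Step 5. Iodine–magnesium exchange on the electron-rich, doubly ortho-substituted iodide may be slower than attack of the magnesium reagents on the methyl ester, or the magnesium alkoxide may close onto the acrylate before it is acetylated. The fallback is a Nozaki–Hiyama–Kishi coupling. Setting out from 7 and 2, CrCl2 with NiCl2 (cat.) in DMF/THF at rt should add a weakly basic arylchromium species to the aldehyde and give, after aqueous work-up, the free racemic benzhydrol F2. Acetylation (Ac2O, pyridine, DMAP, 0 °C) returns to 10.

Step 6. Osmylation may also reach the C3=C4 bond, the benzhydryl acetate may hydrolyze in the aqueous medium, or C3=C4 may shift into conjugation with the new aldehyde. The fallback brings in the aldehyde carbon at the alcohol oxidation level, so no alkene has to be cleaved. It sets out from 4 and 3.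
- 2-Iodoethanol is silylated (Et3SiCl, imidazole) to (2-iodoethoxy)triethylsilane F3.
- The sodium salt of 4 is alkylated with F3 to methyl 2-(dimethoxyphosphoryl)-4-(triethylsilyloxy)butanoate F4.
- Horner–Wadsworth–Emmons reaction of F4 with 3 gives the E aryl iodide F5.
- Iodine–magnesium exchange to the arylmagnesium chloride F6, addition to 2 to give the chloromagnesium alkoxide F7, and acetylation as in step 5 give the benzhydryl acetate F8.
- Direct Swern oxidation of the primary triethylsilyl ether of F8 ((COCl)2, DMSO, CH2Cl2, −78 → −40 °C, then Et3N), which leaves aryl TBS ethers alone, comes back to the route at 12.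

**Further compounds**
F1 | step 7 | methyl (2E)-2-[(4-hydroxy-2-{(4-hydroxy-3,5-dimethoxyphenyl)[(4-methylphenyl)sulfonyl]methyl}-3,5-dimethoxyphenyl)methylidene]-4-oxobutanoate (racemic) | COC(=O)/C(CC=O)=C/c1cc(OC)c(O)c(OC)c1C(c1cc(OC)c(O)c(OC)c1)S(=O)(=O)c1ccc(C)cc1
F2 | step 5 | methyl (2E)-2-[(4-(tert-butyldimethylsilyloxy)-2-{[4-(tert-butyldimethylsilyloxy)-3,5-dimethoxyphenyl](hydroxy)methyl}-3,5-dimethoxyphenyl)methylidene]pent-4-enoate (racemic) | COC(=O)/C(CC=C)=C/c1cc(OC)c(O[Si](C)(C)C(C)(C)C)c(OC)c1C(O)c1cc(OC)c(O[Si](C)(C)C(C)(C)C)c(OC)c1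
F3 | step 6 | (2-iodoethoxy)triethylsilane | CC[Si](CC)(CC)OCCI
F4 | step 6 | methyl 2-(dimethoxyphosphoryl)-4-(triethylsilyloxy)butanoate (racemic) | COC(=O)C(CCO[Si](CC)(CC)CC)P(=O)(OC)OC
F5 | step 6 | methyl (2E)-2-{[4-(tert-butyldimethylsilyloxy)-2-iodo-3,5-dimethoxyphenyl]methylidene}-4-(triethylsilyloxy)butanoate | COC(=O)/C(CCO[Si](CC)(CC)CC)=C/c1cc(OC)c(O[Si](C)(C)C(C)(C)C)c(OC)c1I
F6 | step 6 | arylmagnesium chloride from F5 (formed in the flask) | COC(=O)/C(CCO[Si](CC)(CC)CC)=C/c1cc(OC)c(O[Si](C)(C)C(C)(C)C)c(OC)c1[Mg]Cl
F7 | step 6 | chloromagnesium benzhydryl alkoxide from F6 and 2 (racemic, formed in the flask) | COC(=O)/C(CCO[Si](CC)(CC)CC)=C/c1cc(OC)c(O[Si](C)(C)C(C)(C)C)c(OC)c1C(O[Mg]Cl)c1cc(OC)c(O[Si](C)(C)C(C)(C)C)c(OC)c1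
F8 | step 6 | methyl (2E)-2-[(2-{acetoxy[4-(tert-butyldimethylsilyloxy)-3,5-dimethoxyphenyl]methyl}-4-(tert-butyldimethylsilyloxy)-3,5-dimethoxyphenyl)methylidene]-4-(triethylsilyloxy)butanoate (racemic) | COC(=O)/C(CCO[Si](CC)(CC)CC)=C/c1cc(OC)c(O[Si](C)(C)C(C)(C)C)c(OC)c1C(OC(C)=O)c1cc(OC)c(O[Si](C)(C)C(C)(C)C)c(OC)c1
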